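I could not integrate this scheme by hand, so I looked for a scale on which the flasks differ in time and in little else.

| flask | substrate | coupling partner | time | remark | temperature |
|---|---|---|---|---|---|
| west | 0.073 M | 0.0949 M | 1.0 h | at −20 °C until 20 min, from then on at −35 °C |  |
| north-west | 0.073 M | 0.0949 M | 1.0 h |  | −20 °C |
| north-east | 0.073 M | 0.0949 M | 1.0 h |  | −35 °C |

1. the flask that comes out highest in amount of bis adduct, in percent of the substrate charged, or "all alike" when all lie within 1.5 percentage points (west / north-west / north-east / all alike)
2. bis adduct at the end, in percent of the substrate charged, west
3. bis adduct at the end, in percent of the substrate charged, north-west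
4. bis adduct at the end, in percent of the substrate charged, north-east

- a species is counted by the substrate in it: one homo dimer counts as two
- amounts and yields of bis adduct count crystals too
- a step written with two of one species runs at k times the square of its concentration and takes two of it each time
- given per volume of solution although it is solid: crystals
- at −20 °C the constants are as listed, elsewhere as the activation energies make them

The zero of that scale is the symmetric case. If each step with an activation energy had the same one, cooling would slow those steps by one common factor, like a slower clock. Bis adduct comes from the second coupling, coupling partner with first product, so I started there. Going from −20 °C to −35 °C, its activation energy of 39.0 kJ mol⁻¹ slows that step by 3.21. I called this ratio the cold factor f.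

Then I turned each flask into clock time, the minutes at −20 °C that do the same work. North-west has its full 60 min. North-east has 18.7 min. West has 20 min warm and the rest divided by f, which makes 32.5 min. So I committed to this order: north-west runs longer than west, and west longer than north-east.

The weak link was the single clock. Homo dimer formation has 43.0 kJ mol⁻¹ against 38.0 kJ mol⁻¹ for the first coupling, so cooling slows it by 3.62, more than f. I reforged the link with a selectivity factor: substrate used by the first coupling over substrate used by homo dimer formation, at the start. It is 3.17 at −20 °C and 3.68 at −35 °C, higher in the cold. So I kept the clock, but I expected less homo dimer in a cold flask at equal clock time.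

I reckoned no yields. The forecast did: north-west highest, with 42.3% in west, 51% in north-west and 32% in north-east. It placed west “as if it had spent about 33 minutes” at the warm temperature.

    substrate + coupling partner → first product (k1 = 0.0150 M⁻¹ s⁻¹, Ea1 = 38.0 kJ mol⁻¹)
    2 substrate → homo dimer (k2 = 0.00308 M⁻¹ s⁻¹, Ea2 = 43.0 kJ mol⁻¹)
    crystals ⇌ bis adduct, rate k3*(cs3 - [bis adduct]) while solid is left; crystals form when [bis adduct] > cs3 (cs3 = 0.98 mM, k3 = 0.0452 s⁻¹)
    coupling partner + first product → bis adduct (k4 = 0.0258 M⁻¹ s⁻¹, Ea4 = 39.0 kJ mol⁻¹)
    bis adduct → over-reaction product (k5 = 2.08 × 10⁻⁷ s⁻¹, Ea5 = 93.0 kJ mol⁻¹)
    coupling partner + bis adduct → tris adduct (k6 = 0.00444 M⁻¹ s⁻¹, Ea6 = 59.0 kJ mol⁻¹)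
    (constants at −20 °C)

The flasks gave 41.8% in west, 50.7% in north-west and 31.6% in north-east, so north-west came out highest and the forecast held. West, at 32.5 min of clock, stood just above north-west's 40.3% at 0.500 h. North-east, at 18.7 min, stood just below west's 32.3% at 0.333 h. Then I read north-east at 4.0 h, with amounts and temperature held. Its clock time is 74.7 min, longer than north-west's 60 min. It gave 53.4% of bis adduct against 50.7% in north-west, and homo dimer stood at 18.4% against 19.7% in north-west.

Its constants were drawn at random within sensible limits; the flask was simulated.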